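**Retrosynthetic overview**

1. Target 19 is a furan-2(5H)-one (ring atoms O1, C2, C3, C4, C5) with CH3 on C3, CO2H on C4 and (CH2)14CO2H on the (R)-configured C5. The plan rests on its fully substituted C3=C4 double bond, across which carbonyl carbon C2 and oxygen-bearing C5 lie on the same side. That is the arrangement left when an alkoxide on C5 steers an anti carbometalation of a C3≡C4 alkyne and holds the metal on C3.
2. Both carboxyl groups are taken back last: C4–CO2H to a C4 vinyl group (ozonolysis) and the chain CO2H to CH2OTBS (one chromic acid oxidation serves both ends).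
3. The only ring is made in one flask from propargylic alcohol 7, vinylmagnesium bromide and CO2: C4–vinyl bond, then C2–C3 bond, then O1–C2 lactone closure.
4. Alcohol 7 comes from ynone 6 by asymmetric transfer hydrogenation, and 6 from 16-hexadecanolide through a Weinreb amide and 1-propynylmagnesium bromide.

Key step: step 5

Assumption: 16-hexadecanolide, both Grignard reagents (THF solutions) and RuCl(p-cymene)[(R,R)-TsDPEN] are taken as commercial; the locants O1 and C2 to C5 of the furan-2(5H)-one ring are used throughout, also for the open-chain precursors.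

**Step 1**
Reactants: 1 16-hexadecanolide (oxacycloheptadecan-2-one)
Product: 2 16-hydroxy-N-methoxy-N-methylhexadecanamide
Conditions: MeNH(OMe)·HCl (1.5 equiv), i-PrMgCl (3.0 equiv), THF, −20 → 0 °C; aq NH4Cl
Reagents that add atoms: N,O-dimethylhydroxylamine hydrochloride, CNOC.Cl
Why: Weinreb aminolysis of an ester, in which the chloromagnesium amide made from the amine salt and i-PrMgCl opens the strain-free macrolactone at its acyl carbon as it would an open-chain ester and delivers all sixteen carbons with the two ends already differentiated.

**Step 2**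
Reactants: 2 16-hydroxy-N-methoxy-N-methylhexadecanamide
Product: 3 16-(tert-butyldimethylsilyloxy)-N-methoxy-N-methylhexadecanamide
Conditions: TBSCl, imidazole, CH2Cl2, rt
Reagents that add atoms: tert-butyldimethylsilyl chloride, CC(C)(C)[Si](C)(C)Cl
Why: Standard silylation of a primary alcohol, giving an ether that tolerates the Grignard steps and keeps the long chain soluble, and that the final acidic oxidation removes without a separate operation.

**Step 3**
Reactants: 3 16-(tert-butyldimethylsilyloxy)-N-methoxy-N-methylhexadecanamide, 4 1-propynylmagnesium bromide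
Product: 6 19-(tert-butyldimethylsilyloxy)nonadec-2-yn-4-one, via tetrahedral magnesium adduct 5 (not isolated)
Conditions: 1-propynylMgBr (1.5 equiv), THF, 0 °C; poured into cold 1 M aq HCl
Reagents that add atoms: 1-propynylmagnesium bromide, CC#C[Mg]Br
Why: Weinreb ketone synthesis, in which the N-methoxy chelate 5 stops the alkynyl Grignard after one addition and the cold acidic inverse quench protonates the released amine before it can add to the ynone.

**Step 4**
Reactants: 6 19-(tert-butyldimethylsilyloxy)nonadec-2-yn-4-one
Product: 7 (4R)-19-(tert-butyldimethylsilyloxy)nonadec-2-yn-4-ol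
Conditions: Ru[(R,R)-TsDPEN](p-cymene) (2 mol %, from RuCl(p-cymene)[(R,R)-TsDPEN] and KOH), i-PrOH, rt
Reagents that add atoms: none
Why: Noyori asymmetric transfer hydrogenation of an alkynyl ketone, in which the alkyne takes the place of the aryl group in the six-membered Ru–H/N–H transition state so that the (R,R)-ligand should deliver hydride to the face giving the (4R)-carbinol, with the triple bond left untouched.

**Step 5**
Reactants: 7 (4R)-19-(tert-butyldimethylsilyloxy)nonadec-2-yn-4-ol, 8 vinylmagnesium bromide, 9 carbon dioxide
Product: 13 (5R)-5-[15-(tert-butyldimethylsilyloxy)pentadecyl]-3-methyl-4-vinylfuran-2(5H)-one, via bromomagnesium alkoxide 10 (not isolated), via oxamagnesole 11 (not isolated), via Z-hydroxy acid 12 (not isolated)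
Conditions: vinylMgBr (3.5 equiv), CuI (10 mol %), THF, 0 °C → rt; CO2 (1 atm), −20 °C → rt; 1 M aq HCl, 0 °C
Reagents that add atoms: vinylmagnesium bromide, C=C[Mg]Br; carbon dioxide, O=C=O
Why: The first equivalent of vinylmagnesium bromide deprotonates 7 to alkoxide 10 (ethene escapes), and a vinylcopper species formed from CuI then places the vinyl group on the alkyne carbon next to the carbinol while magnesium ends on the methyl-bearing carbon, bound to the alkoxide oxygen in the five-membered 2,5-dihydro-1,2-oxamagnesole 11, so the addition is anti and the metal sits cis to C5. The alkenyl–magnesium bond takes up CO2 with retention of alkene geometry (C2–C3 bond), and acidification gives Z-hydroxy acid 12, whose C5 hydroxyl closes the butenolide on the carboxyl carbon by a 5-exo-trig acyl substitution (O1–C2 bond). The closest known reaction type is the copper-catalysed anti-carbomagnesiation of propargylic alcohols with capture of the cyclic alkenylmagnesium by electrophiles, CO2 included, to give butenolides. No stereocentre is created; the step needs regioselectivity (vinyl on the proximal carbon) and anti stereoselectivity, and both follow from the C5 alkoxide, since only that mode of addition gives the chelated metallacycle. The C5 configuration from step 4 is carried through, because no bond to C5 is broken and the carbinol is present as an alkoxide throughout. The CH3 end of the alkyne thereby arrives on C3, and the new C4 vinyl substituent is the handle that step 6 cuts down to the carboxyl carbon.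

**Step 6**
Reactants: 13 (5R)-5-[15-(tert-butyldimethylsilyloxy)pentadecyl]-3-methyl-4-vinylfuran-2(5H)-one
Product: 15 (2R)-2-[15-(tert-butyldimethylsilyloxy)pentadecyl]-4-methyl-5-oxo-2,5-dihydrofuran-3-carbaldehyde, via secondary ozonide 14 (not isolated)
Conditions: O3, CH2Cl2, −78 °C (stopped at first excess); PPh3, −78 °C → rt
Reagents that add atoms: ozone, [O-][O+]=O
Why: Ozonolysis by the Criegee mechanism with reductive work-up, in which electrophilic ozone should take the terminal γ,δ-double bond of the dienoate well ahead of the tetrasubstituted C3=C4 bond conjugated to the lactone carbonyl, and PPh3 reduces ozonide 14 under neutral conditions that do not enolise C5.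

**Step 7**
Reactants: 15 (2R)-2-[15-(tert-butyldimethylsilyloxy)pentadecyl]-4-methyl-5-oxo-2,5-dihydrofuran-3-carbaldehyde
Product: 19 (2R)-2-(14-carboxytetradecyl)-4-methyl-5-oxo-2,5-dihydrofuran-3-carboxylic acid, via silyl ether acid 16 (not isolated), via hydroxy acid 17 (not isolated), via oxo acid 18 (not isolated)
Conditions: CrO3, H2SO4, H2O, acetone, 0 °C → rt
Reagents that add atoms: water, O
Why: Jones oxidation, in which the electron-poor aldehyde is oxidised through its hydrate to acid 16, the aqueous acid cleaves the primary silyl ether to alcohol 17, and this is oxidised by way of aldehyde 18 to the second carboxyl group, the acidic medium leaving the lactone and the C5 configuration alone.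

**Compound list**

1 | 16-hexadecanolide (oxacycloheptadecan-2-one) | O=C1CCCCCCCCCCCCCCCO1 | starting material
2 | 16-hydroxy-N-methoxy-N-methylhexadecanamide | CON(C)C(=O)CCCCCCCCCCCCCCCO | intermediate
3 | 16-(tert-butyldimethylsilyloxy)-N-methoxy-N-methylhexadecanamide | CON(C)C(=O)CCCCCCCCCCCCCCCO[Si](C)(C)C(C)(C)C | intermediate
4 | 1-propynylmagnesium bromide | CC#C[Mg]Br | starting material
5 | bromomagnesium 19-(tert-butyldimethylsilyloxy)-4-[methoxy(methyl)amino]nonadec-2-yn-4-olate (tetrahedral adduct, racemic at C4) | CC#CC(O[Mg]Br)(N(C)OC)CCCCCCCCCCCCCCCO[Si](C)(C)C(C)(C)C | intermediate (not isolated)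
6 | 19-(tert-butyldimethylsilyloxy)nonadec-2-yn-4-one | CC#CC(=O)CCCCCCCCCCCCCCCO[Si](C)(C)C(C)(C)C | intermediate
7 | (4R)-19-(tert-butyldimethylsilyloxy)nonadec-2-yn-4-ol | CC#C[C@@H](CCCCCCCCCCCCCCCO[Si](C)(C)C(C)(C)C)O | intermediate
8 | vinylmagnesium bromide | C=C[Mg]Br | starting material
9 | carbon dioxide | O=C=O | starting material
10 | bromomagnesium (4R)-19-(tert-butyldimethylsilyloxy)nonadec-2-yn-4-olate | CC#C[C@@H](CCCCCCCCCCCCCCCO[Si](C)(C)C(C)(C)C)O[Mg]Br | intermediate (not isolated)
11 | (5R)-5-[15-(tert-butyldimethylsilyloxy)pentadecyl]-3-methyl-4-vinyl-2,5-dihydro-1,2-oxamagnesole | CC1=C(C=C)[C@@H](CCCCCCCCCCCCCCCO[Si](C)(C)C(C)(C)C)O[Mg]1 | intermediate (not isolated)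
12 | (2Z,4R)-19-(tert-butyldimethylsilyloxy)-3-ethenyl-4-hydroxy-2-methylnonadec-2-enoic acid | C/C(C(=O)O)=C(\C=C)[C@@H](CCCCCCCCCCCCCCCO[Si](C)(C)C(C)(C)C)O | intermediate (not isolated)
13 | (5R)-5-[15-(tert-butyldimethylsilyloxy)pentadecyl]-3-methyl-4-vinylfuran-2(5H)-one | CC1=C(C=C)[C@@H](CCCCCCCCCCCCCCCO[Si](C)(C)C(C)(C)C)OC1=O | intermediate
14 | (5R)-5-[15-(tert-butyldimethylsilyloxy)pentadecyl]-3-methyl-4-(1,2,4-trioxolan-3-yl)furan-2(5H)-one (either epimer at the trioxolane carbon) | CC1=C(C2OCOO2)[C@@H](CCCCCCCCCCCCCCCO[Si](C)(C)C(C)(C)C)OC1=O | intermediate (not isolated)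
15 | (2R)-2-[15-(tert-butyldimethylsilyloxy)pentadecyl]-4-methyl-5-oxo-2,5-dihydrofuran-3-carbaldehyde | CC1=C(C=O)[C@@H](CCCCCCCCCCCCCCCO[Si](C)(C)C(C)(C)C)OC1=O | intermediate
16 | (2R)-2-[15-(tert-butyldimethylsilyloxy)pentadecyl]-4-methyl-5-oxo-2,5-dihydrofuran-3-carboxylic acid | CC1=C(C(=O)O)[C@@H](CCCCCCCCCCCCCCCO[Si](C)(C)C(C)(C)C)OC1=O | intermediate (not isolated)
17 | (2R)-2-(15-hydroxypentadecyl)-4-methyl-5-oxo-2,5-dihydrofuran-3-carboxylic acid | CC1=C(C(=O)O)[C@@H](CCCCCCCCCCCCCCCO)OC1=O | intermediate (not isolated)
18 | (2R)-4-methyl-5-oxo-2-(15-oxopentadecyl)-2,5-dihydrofuran-3-carboxylic acid | CC1=C(C(=O)O)[C@@H](CCCCCCCCCCCCCCC=O)OC1=O | intermediate (not isolated)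
19 | (2R)-2-(14-carboxytetradecyl)-4-methyl-5-oxo-2,5-dihydrofuran-3-carboxylic acid | CC1=C(C(=O)O)[C@@H](CCCCCCCCCCCCCCC(=O)O)OC1=O | target

**Step count and risks**

Total steps: 7. Longest linear sequence: 7 steps (1 to 19).

Steps most likely to fail:

Step 5. The internally chelated, tetrasubstituted alkenylmagnesium 11 may take up CO2 more slowly than it is protonated on work-up, so that the metallacycle is returned as the uncarboxylated dienol. A D2O-quenched aliquot taken before CO2 is admitted would show whether the carbometalation itself is complete. The fallback sets out from 7 and comes back at 13. The same copper-catalysed vinylmagnesiation is run, but the metallacycle is quenched with I2 in THF at −20 °C, a much faster electrophile than CO2, to give the iodo dienol (2Z,4R)-19-(tert-butyldimethylsilyloxy)-3-ethenyl-2-iodononadec-2-en-4-ol F1. Carbon C2 is then introduced with PdCl2(PPh3)2 (cat.), CO (1 atm) and K2CO3 in THF at rt. Oxidative addition of the C–I bond to zerovalent palladium formed in the flask, CO insertion and capture of the acylpalladium by the C5 hydroxyl should give 13; this is the known cyclocarbonylation of Z-γ-iodoallylic alcohols to butenolides.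

Step 6. Over-oxidation is the concern: once the vinyl group is consumed, ozone may go on to attack the ring C3=C4 bond, or the ozonide may fragment abnormally next to the lactone. The fallback sets out from 13 and comes back at 15. OsO4 (cat.) with NMO in acetone/H2O at rt should dihydroxylate only the monosubstituted alkene, since the tetrasubstituted, electron-poor ring alkene is far slower, giving the diol (5R)-5-[15-(tert-butyldimethylsilyloxy)pentadecyl]-4-(1,2-dihydroxyethyl)-3-methylfuran-2(5H)-one F2 as either epimer. NaIO4 in THF/H2O then cleaves the glycol to aldehyde 15.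

Step 7. The silyl ether may be cleaved incompletely under the acidic chromium conditions, or alcohol 17 and aldehyde 18 may combine to a hemiacetal that is oxidised to a dimeric ester. The fallback sets out from 15 and comes back at 19, with each oxidation level changed by a selective reagent and the intermediates isolated. Pinnick oxidation (NaClO2, NaH2PO4, 2-methyl-2-butene, t-BuOH/H2O) gives acid 16. HF·pyridine in THF at 0 °C → rt frees alcohol 17. TEMPO (cat.) with PhI(OAc)2 in MeCN/H2O oxidises the primary alcohol to the acid 19. This fallback makes no compound outside the compound list (F0).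

**Further compounds**

F1 | step 5 | (2Z,4R)-19-(tert-butyldimethylsilyloxy)-3-ethenyl-2-iodononadec-2-en-4-ol | C/C(I)=C(\C=C)[C@@H](CCCCCCCCCCCCCCCO[Si](C)(C)C(C)(C)C)O
F2 | step 6 | (5R)-5-[15-(tert-butyldimethylsilyloxy)pentadecyl]-4-(1,2-dihydroxyethyl)-3-methylfuran-2(5H)-one (either epimer at the new carbinol carbon) | CC1=C(C(O)CO)[C@@H](CCCCCCCCCCCCCCCO[Si](C)(C)C(C)(C)C)OC1=O
F0 | step 7 | none | none
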